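Count what is left.

all flasks: substrate 2.0 × 10⁻⁴ M

|  | reagent | remark | time |
|---|---|---|---|
| noon | 0.21 mM | the very flask that is asked about, followed so far |  |
| flask | 0.210 mM |  | 8.0 min |

noon run (percent of the substrate charged)

| time / min | intermediate A / % | product / % |
|---|---|---|
| 0.167 | 22.8 | 0.3 |
| 0.500 | 40.4 | 2.3 |
| 1.33 | 29.0 | 22.9 |
| 4.00 | 0 | 70.2 |

(standard deviation of a reading: 1 percentage point)

- the best time, 8.0 min at the latest, for intermediate A
- the amount of intermediate A, in percent of the substrate charged, at that time
- earliest time at which at least nineteen twentieths of that best amount are there, in min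
- latest time at which they still are, in min

- the analysis behind the earlier runs scatters by 1 percentage point, standard deviation

We take intermediate A as made from the substrate and lost, each step in proportion to what is there, and reckon in percent of the charge. At 0.167 min, counting what has gone as intermediate A and product, we reckon from the noon run of this flask that 76.9% of the substrate is left, so the making constant reads

k = ln(1/left)/t = 1.57 min⁻¹.

Let the loss constant be r·k. At the top, making equals loss:

k·c(substrate) = r·k·c(intermediate A), so c(substrate)/c(intermediate A) = r.

The substrate left follows from k, which gives

t(top) = ln(1/r) / (k(1 − r)), height = r^(r/(1 − r)).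

Two extreme versions can be solved in the head:

r = 1: top at 0.637 min, height 36.8%; at 0.500 min it holds 35.8%.

r = 0.5: top at 0.883 min, height 50.0%; at 0.500 min it holds 43.9%.

The noon reading of 40.4% at that time lies above the first and below the second. Placing r in proportion gives the loss ratio, the substrate left over intermediate A at the top, 0.716. Our top then stands at 0.749 min with 43.1%.

The forecast, reasoning that “Formation and loss balance” at the top, puts 42.5% at 0.75 min, held from 0.5 min to 1 min.

The flask gives 41.5% at 0.655 min, held from 0.466 min to 0.889 min.

    substrate → intermediate A (k = 0.0288 s⁻¹)
    intermediate A ⇌ intermediate B (K = 0.340, k = 7.21 × 10⁻⁴ s⁻¹)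
    intermediate A → intermediate C (k = 0.0217 s⁻¹)
    reagent + intermediate C → product (k = 85.1 L mol⁻¹ s⁻¹)

At 0.655 min this flask holds substrate 32.2% and intermediate A 41.5%, so the loss ratio, read from the noon run as 0.716, comes from these two amounts as 0.777. We carry this ratio, reckoned on the charge, unchanged to a neighbour flask charged with 1.2 × 10⁻⁴ M of substrate, and the height rule gives 41.5% for it. That neighbour reaches a top of 41.5%.

The readings were generated by integration for an exercise.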